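The numbers were set for the occasion; the run is a simulation.

The constants stood at 80 °C, and with them I asked what one L is worth in G before Z takes it away.

    Q → L + G (k1 = 28 h⁻¹, Ea1 = 92.0 kJ mol⁻¹)
    J.L ⇌ Q (K2 = 0.30, k2 = 21 h⁻¹, Ea2 = 112 kJ mol⁻¹, ΔH2 = −10.0 kJ mol⁻¹)
    J + L ⇌ J.L (K3 = 20 L mol⁻¹, k3 = 240 L mol⁻¹ h⁻¹, Ea3 = 59.0 kJ mol⁻¹, ΔH3 = −20.0 kJ mol⁻¹)
    L + Z ⇌ L.Z (K4 = 3400 L mol⁻¹, k4 = 120 L mol⁻¹ h⁻¹, Ea4 = 78.0 kJ mol⁻¹, ΔH4 = 6.00 kJ mol⁻¹)
    (constants at 80 °C)

the same everywhere: J 0.10 M; L 5.0 mM; Z 13 mM; time 2.0 h
- alder: temperature 50 °C
- ash: temperature 80 °C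
- larch: temperature 20 °C

- the best flask by amount of G, in percent of the J charged; "all alike" if 1.5 percentage points covers them all (alder / ash / larch / all alike)
- amount of G at the end, in percent of the J charged, alder
- amount of G at the end, in percent of the J charged, ash
- amount of G at the end, in percent of the J charged, larch

- constants are those at 80 °C; use the activation energies and enthalpies for any other temperature

I wrote the balance of L, the smaller charge: 5.0 mM against 13 mM of Z, so L is the limiting reagent of the trapping. The sum [L] + [J.L] + [Q] + [L.Z] stays equal to the charge, and in ash binding of J, at 24.0 h⁻¹, outran trapping, at 1.56 h⁻¹. I therefore let the round settle first. Of the Q made in ash, a share 0.286 goes on to G, so J.L turns into G at 6.00 h⁻¹. That gives [J.L]/[L] = 1.33.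

Dividing the rate of making G by the rate of making L.Z gives the worth of the catalyst, the G made per L.Z formed, 5.13, a kind of turnover number.

Now the question turned round: for ash to use up its J, each L lost had to carry 20.0 turnovers. At the charged [J] and [Z], ash stood at about a quarter of that; I took this figure as a pace at those concentrations and not as a ceiling on G. The clock comes next. Spread over L, J.L and Q, the working catalyst was lost at 0.596 h⁻¹, so in 2.0 h I reckoned 17.9% for ash. For the ranking I had less: the release of G from Q speeds up by a factor 610 from larch to ash, and I bet on ash.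

The forecast put ash first, with 1.4%, 17% and 0.001% for alder, ash and larch, noting that “Z slowly traps L as L.Z”.

The simulation gave 1.44% in alder, 17.4% in ash and 0% in larch, so ash came first.

In ash after 2.00 h, L.Z held 64.3% of the catalyst, and the G per L.Z formed read 5.41, against the 5.13 I had reckoned. What held ash at 17.4% was in part the reading at that time together with the backward run from Q to J.L: the same flask read 40.9% after 20.0 h, and without that backward run it reached 33.7% at the asked time. One more flask was ash with 0.020 M of L, so Z was the smaller charge there; my worth holds no [L], and at 5.13 G for each L.Z formed, the L.Z standing in that flask at 2.00 h, 51.0% of its catalyst, stood for 52.3% of the J. That flask gave more, 62.8%, with 21.5% of its Z unbound.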